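Helenien is disconnected at the C6–C7 single bond that links ring A (the 3-acyloxy β-ring) to the nonaene chain. The route exploits two features: C6 is a tetrasubstituted ring sp2 carbon flanked by quaternary C1 and methyl-bearing C5, so the corresponding 2,2,6-trimethylcyclohexanone gives a single enol triflate, and C7 is the terminus of an all-E polyene, available as an E-vinylstannane. A final palladium-catalysed Stille coupling joins the ring A triflate to a C31 nonaenylstannane that already carries ring B (the ε-ring) and its palmitate, forming the C6–C7 bond with retention of the C7=C8 geometry and delivering the target directly, without protecting groups.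

Key step: step 13

Remarks: carotenoid numbering is used throughout (ring A = β-ring C1–C6; chain C7 to C15, then C15' to C7'; ring B = ε-ring C1'–C6'). (R)-α-Ionone 1, (4R,6R)-actinol 23, dialdehyde 11 and enynol 14 are assumed to be purchasable in the stated form. Compounds 3, 5, 6 and 8 are carried as both epimers at the side-chain carbinol carbon, which is erased in step 5.

Step 1
Reactants: 1 (R)-α-ionone; 2 vinylmagnesium bromide
Product: 3 vinyl-α-ionol = (1E)-3-methyl-1-[(1R)-2,6,6-trimethylcyclohex-2-en-1-yl]penta-1,4-dien-3-ol (both carbinol epimers)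
Conditions: CH2=CHMgBr (1.3 equiv), THF, −20 to 0 °C; aq. NH4Cl
Reagents that add atoms: vinylmagnesium bromide, C=C[Mg]Br
Why: Grignard 1,2-addition to the methyl enone is fast and leaves C6' untouched; the new carbinol centre forms without control, which is harmless because step 5 erases it, and the tertiary alcohol masks the side-chain carbonyl carbon for the next two steps.

Step 2
Reactants: 3 vinyl-α-ionol; 4 tert-butyl hydroperoxide
Product: 5 (4R)-4-[(1E)-3-hydroxy-3-methylpenta-1,4-dien-1-yl]-3,5,5-trimethylcyclohex-2-en-1-one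
Conditions: t-BuOOH (5 equiv), Rh2(cap)4 (1 mol %, cap = caprolactamate), K2CO3, CH2Cl2, rt
Reagents that add atoms: tert-butyl hydroperoxide, CC(C)(C)OO
Why: Radical allylic C–H oxidation by tert-butylperoxyl radicals should attack the only unhindered ring allylic methylene (C3'), as in the known oxidation of α-ionone and its acetals to the 3-oxo compounds, because the C6' methine is shielded between C1' and the side chain and the tertiary carbinol has no oxidisable C–H.

Step 3
Reactants: 5 ring B enone
Product: 6 (1R,4R)-4-[(1E)-3-hydroxy-3-methylpenta-1,4-dien-1-yl]-3,5,5-trimethylcyclohex-2-en-1-ol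
Conditions: LiBH(s-Bu)3 (2.5 equiv), THF, −78 °C; then NaOH, H2O2, 0 °C
Reagents that add atoms: none
Why: 1,2-Reduction of a β,β-disubstituted cyclohexenone by a bulky trialkylborohydride; the C6' side chain sits pseudoaxial (A1,2 strain with the C5' methyl), so the C1' methyl trans to it is axial and blocks axial hydride delivery, and equatorial attack from the side-chain face should give the pseudoaxial 3'-OH trans to the chain, i.e. (3'R).

Step 4
Reactants: 6 diol; 7 palmitoyl chloride
Product: 8 (1R,4R)-4-[(1E)-3-hydroxy-3-methylpenta-1,4-dien-1-yl]-3,5,5-trimethylcyclohex-2-en-1-yl hexadecanoate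
Conditions: C15H31COCl (1.05 equiv), pyridine, DMAP (cat.), CH2Cl2, 0 °C
Reagents that add atoms: palmitoyl chloride, CCCCCCCCCCCCCCCC(=O)Cl
Why: Nucleophile-catalysed acylation distinguishes the secondary allylic alcohol from the hindered tertiary one and proceeds with retention at C3'.

Step 5
Reactants: 8 monopalmitate; 9 triphenylphosphonium bromide (PPh3·HBr)
Product: 10 [(2E,4E)-5-[(1R,4R)-4-(hexadecanoyloxy)-2,6,6-trimethylcyclohex-2-en-1-yl]-3-methylpenta-2,4-dien-1-yl]triphenylphosphonium bromide
Conditions: PPh3·HBr (1.05 equiv), CH2Cl2, rt, dark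
Reagents that add atoms: triphenylphosphonium bromide, [Br-].c1ccc(cc1)[PH+](c1ccccc1)c1ccccc1
Why: Acid-promoted ionisation of the tertiary bis-allylic alcohol gives a pentadienyl cation that PPh3 traps at its unhindered primary terminus (SN1-type allylic transposition, the classical C15 Wittig salt synthesis from vinyl-ionols), giving the thermodynamically favoured 7'E,9'E salt from both carbinol epimers, while the secondary allylic ester at C3' is far less ionisable and no nucleophilic solvent is present.

Step 6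
Reactants: 10 ring B C15 phosphonium bromide; 11 (2E,4E,6E)-2,7-dimethylocta-2,4,6-trienedial
Product: 13 C25 apo-aldehyde (2E,4E,6E,8E,10E,12E)-13-[(1R,4R)-4-(hexadecanoyloxy)-2,6,6-trimethylcyclohex-2-en-1-yl]-2,7,11-trimethyltrideca-2,4,6,8,10,12-hexaenal, via phosphonium ylide 12 (not isolated)
Conditions: 11 (2.5 equiv), 1,2-epoxybutane/CH2Cl2, reflux; then I2 (cat.), CH2Cl2, daylight, rt
Reagents that add atoms: 2,7-dimethylocta-2,4,6-trienedial, O=C/C(C)=C/C=C/C=C(C)/C=O
Why: Wittig olefination under neutral epoxide conditions (1,2-epoxybutane takes up HBr and releases the ylide) should keep the palmitate intact, excess dialdehyde should limit double olefination, and iodine-catalysed equilibration should bring the new C11'=C12' bond to E.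

Step 7
Reactants: 14 (E)-3-methylpent-2-en-4-yn-1-ol; 15 tributyltin hydride
Product: 16 (2E,4E)-3-methyl-5-(tributylstannyl)penta-2,4-dien-1-ol
Conditions: Bu3SnH (1.1 equiv), PdCl2(PPh3)2 (2 mol %), THF, 0 °C to rt
Reagents that add atoms: tributyltin hydride, CCCC[SnH](CCCC)CCCC
Why: Palladium-catalysed syn-hydrostannylation of the terminal alkyne of a conjugated enyne places tin on the terminal carbon and should give the E-vinylstannane with the existing E-alkene unchanged.

Step 8
Reactants: 16 stannyl dienol; 17 carbon tetrabromide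
Product: 18 tributyl[(1E,3E)-5-bromo-3-methylpenta-1,3-dien-1-yl]stannane
Conditions: CBr4, PPh3, CH2Cl2, −20 to 0 °C
Reagents that add atoms: carbon tetrabromide, BrC(Br)(Br)Br
Why: Appel bromination converts the primary allylic alcohol into the bromide under neutral conditions, so the acid-labile vinyl C–Sn bond should survive.

Step 9
Reactants: 18 stannyl dienyl bromide; 19 triethyl phosphite
Product: 20 diethyl [(2E,4E)-3-methyl-5-(tributylstannyl)penta-2,4-dien-1-yl]phosphonate
Conditions: P(OEt)3 (3 equiv, neat), 90 °C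
Reagents that add atoms: triethyl phosphite, CCOP(OCC)OCC
Why: Michaelis–Arbuzov reaction of a primary allylic bromide, to which the vinylstannane is inert.

Step 10
Reactants: 20 stannyl dienyl phosphonate; 13 C25 apo-aldehyde
Product: 22 (1R,4R)-3,5,5-trimethyl-4-[(1E,3E,5E,7E,9E,11E,13E,15E,17E)-3,7,12,16-tetramethyl-18-(tributylstannyl)octadeca-1,3,5,7,9,11,13,15,17-nonaen-1-yl]cyclohex-2-en-1-yl hexadecanoate, via potassium phosphonate carbanion 21 (not isolated)
Conditions: KN(SiMe3)2 (1.0 equiv), THF, −78 °C; then 13, −78 to 0 °C, dark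
Reagents that add atoms: none
Why: Horner–Wadsworth–Emmons olefination with a preformed allylic phosphonate anion should be E-selective for the new C11=C12 bond, and the stabilised anion should add to the aldehyde much faster than it attacks the secondary palmitate or removes the remote C6' hydrogen.

Step 11
Reactants: 23 (4R,6R)-actinol = (4R,6R)-4-hydroxy-2,2,6-trimethylcyclohexanone; 7 palmitoyl chloride
Product: 24 (1R,5R)-3,3,5-trimethyl-4-oxocyclohexyl hexadecanoate
Conditions: C15H31COCl (1.1 equiv), pyridine, DMAP (cat.), CH2Cl2, 0 °C to rt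
Reagents that add atoms: palmitoyl chloride, CCCCCCCCCCCCCCCC(=O)Cl
Why: Standard acylation of the secondary alcohol with retention at the carbinol carbon, which becomes C3 of ring A.

Step 12
Reactants: 24 actinol palmitate; 25 triflic anhydride
Product: 26 (1R)-3,5,5-trimethyl-4-[(trifluoromethanesulfonyl)oxy]cyclohex-3-en-1-yl hexadecanoate
Conditions: Tf2O (1.5 equiv), 2,6-di-tert-butyl-4-methylpyridine (2 equiv), CH2Cl2, 0 °C to reflux
Reagents that add atoms: triflic anhydride, O=S(=O)(OS(=O)(=O)C(F)(F)F)C(F)(F)F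
Why: Stang enol triflate formation (O-sulfonylation of the ketone, then deprotonation by the hindered pyridine) can give only the C5=C6 triflate because C1 is quaternary; the non-nucleophilic base spares the ester, and the methyl-bearing stereocentre of actinol is erased on purpose while C3 is untouched.

Step 13
Reactants: 26 ring A enol triflate; 22 nonaenylstannane
Product: 27 helenien = (3R,3'R,6'R)-β,ε-carotene-3,3'-diyl dihexadecanoate
Conditions: Pd2(dba)3 (5 mol %), AsPh3 (40 mol %), NMP/THF, 55 °C, Ar, dark; crystallisation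
Reagents that add atoms: none
Why: Zerovalent palladium inserts into the C6–O bond of vinyl triflate 26, the E-vinyl group of 22 passes from tin to palladium with retention, and reductive elimination forms the C6–C7 bond (Stille coupling). The closest known reaction is the coupling of the hindered 2,6,6-trimethylcyclohexenyl triflate with dienyl- to tetraenylstannanes under Pd2(dba)3/AsPh3 in NMP used for retinoids, extended here to a nonaenylstannane. No ring is closed and no stereocentre is created: the C7=C8 E geometry comes from the stannane and is transferred stereospecifically, and the C5=C6 position is fixed by the enol triflate. The centres C3, C3' and C6' are remote from the reacting carbons and the medium is neutral, so neither the two palmitates nor the doubly allylic C6'–H should be affected. The step needs transmetalation at a tetrasubstituted vinylpalladium centre to outrun stannane homocoupling and thermal Z/E drift, which the weakly bound AsPh3 ligand and the polar solvent are expected to secure; chemoselectivity is inherent, since the triflate and the single sp2 C–Sn bond are the only reactive sites.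

Compound list
1 | (R)-α-ionone | CC(=O)/C=C/[C@H]1C(C)=CCCC1(C)C | starting material
2 | vinylmagnesium bromide | C=C[Mg]Br | starting material
3 | vinyl-α-ionol, (1E)-3-methyl-1-[(1R)-2,6,6-trimethylcyclohex-2-en-1-yl]penta-1,4-dien-3-ol, both carbinol epimers | C=CC(C)(O)/C=C/[C@H]1C(C)=CCCC1(C)C | intermediate
4 | tert-butyl hydroperoxide | CC(C)(C)OO | starting material
5 | (4R)-4-[(1E)-3-hydroxy-3-methylpenta-1,4-dien-1-yl]-3,5,5-trimethylcyclohex-2-en-1-one | C=CC(C)(O)/C=C/[C@H]1C(C)=CC(=O)CC1(C)C | intermediate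
6 | (1R,4R)-4-[(1E)-3-hydroxy-3-methylpenta-1,4-dien-1-yl]-3,5,5-trimethylcyclohex-2-en-1-ol | C=CC(C)(O)/C=C/[C@H]1C(C)=C[C@H](O)CC1(C)C | intermediate
7 | palmitoyl chloride (hexadecanoyl chloride) | CCCCCCCCCCCCCCCC(=O)Cl | starting material
8 | (1R,4R)-4-[(1E)-3-hydroxy-3-methylpenta-1,4-dien-1-yl]-3,5,5-trimethylcyclohex-2-en-1-yl hexadecanoate | C=CC(C)(O)/C=C/[C@H]1C(C)=C[C@H](OC(=O)CCCCCCCCCCCCCCC)CC1(C)C | intermediate
9 | triphenylphosphonium bromide (PPh3·HBr) | [Br-].c1ccc(cc1)[PH+](c1ccccc1)c1ccccc1 | starting material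
10 | [(2E,4E)-5-[(1R,4R)-4-(hexadecanoyloxy)-2,6,6-trimethylcyclohex-2-en-1-yl]-3-methylpenta-2,4-dien-1-yl]triphenylphosphonium bromide | [Br-].c1ccc(cc1)[P+](c1ccccc1)(c1ccccc1)C/C=C(C)/C=C/[C@H]1C(C)=C[C@H](OC(=O)CCCCCCCCCCCCCCC)CC1(C)C | intermediate
11 | (2E,4E,6E)-2,7-dimethylocta-2,4,6-trienedial | O=C/C(C)=C/C=C/C=C(C)/C=O | starting material
12 | phosphonium ylide of 10 | c1ccc(cc1)[P+](c1ccccc1)(c1ccccc1)[CH-]/C=C(C)/C=C/[C@H]1C(C)=C[C@H](OC(=O)CCCCCCCCCCCCCCC)CC1(C)C | intermediate
13 | (2E,4E,6E,8E,10E,12E)-13-[(1R,4R)-4-(hexadecanoyloxy)-2,6,6-trimethylcyclohex-2-en-1-yl]-2,7,11-trimethyltrideca-2,4,6,8,10,12-hexaenal | O=C/C(C)=C/C=C/C=C(C)/C=C/C=C(C)/C=C/[C@H]1C(C)=C[C@H](OC(=O)CCCCCCCCCCCCCCC)CC1(C)C | intermediate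
14 | (E)-3-methylpent-2-en-4-yn-1-ol | C#C/C(C)=C/CO | starting material
15 | tributyltin hydride | CCCC[SnH](CCCC)CCCC | starting material
16 | (2E,4E)-3-methyl-5-(tributylstannyl)penta-2,4-dien-1-ol | CCCC[Sn](CCCC)(CCCC)/C=C/C(C)=C/CO | intermediate
17 | carbon tetrabromide | BrC(Br)(Br)Br | starting material
18 | tributyl[(1E,3E)-5-bromo-3-methylpenta-1,3-dien-1-yl]stannane | CCCC[Sn](CCCC)(CCCC)/C=C/C(C)=C/CBr | intermediate
19 | triethyl phosphite | CCOP(OCC)OCC | starting material
20 | diethyl [(2E,4E)-3-methyl-5-(tributylstannyl)penta-2,4-dien-1-yl]phosphonate | CCCC[Sn](CCCC)(CCCC)/C=C/C(C)=C/CP(=O)(OCC)OCC | intermediate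
21 | potassium salt of the α-carbanion of phosphonate 20 | [K+].CCCC[Sn](CCCC)(CCCC)/C=C/C(C)=C/[CH-]P(=O)(OCC)OCC | intermediate
22 | (1R,4R)-3,5,5-trimethyl-4-[(1E,3E,5E,7E,9E,11E,13E,15E,17E)-3,7,12,16-tetramethyl-18-(tributylstannyl)octadeca-1,3,5,7,9,11,13,15,17-nonaen-1-yl]cyclohex-2-en-1-yl hexadecanoate | CCCC[Sn](CCCC)(CCCC)/C=C/C(C)=C/C=C/C(C)=C/C=C/C=C(C)/C=C/C=C(C)/C=C/[C@H]1C(C)=C[C@H](OC(=O)CCCCCCCCCCCCCCC)CC1(C)C | intermediate
23 | (4R,6R)-actinol, (4R,6R)-4-hydroxy-2,2,6-trimethylcyclohexanone | O[C@@H]1C[C@@H](C)C(=O)C(C)(C)C1 | starting material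
24 | (1R,5R)-3,3,5-trimethyl-4-oxocyclohexyl hexadecanoate | CCCCCCCCCCCCCCCC(=O)O[C@@H]1C[C@@H](C)C(=O)C(C)(C)C1 | intermediate
25 | triflic anhydride | O=S(=O)(OS(=O)(=O)C(F)(F)F)C(F)(F)F | starting material
26 | (1R)-3,5,5-trimethyl-4-[(trifluoromethanesulfonyl)oxy]cyclohex-3-en-1-yl hexadecanoate | CCCCCCCCCCCCCCCC(=O)O[C@@H]1CC(C)=C(OS(=O)(=O)C(F)(F)F)C(C)(C)C1 | intermediate
27 | helenien, (3R,3'R,6'R)-β,ε-carotene-3,3'-diyl dihexadecanoate | CCCCCCCCCCCCCCCC(=O)O[C@@H]1CC(C)=C(/C=C/C(C)=C/C=C/C(C)=C/C=C/C=C(C)/C=C/C=C(C)/C=C/[C@H]2C(C)=C[C@H](OC(=O)CCCCCCCCCCCCCCC)CC2(C)C)C(C)(C)C1 | target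

Total step count: 13. Longest linear sequence: 8 steps (steps 1–6, 10 and 13).

Steps most likely to fail

Step 13 (key Stille coupling). Transmetalation at the hindered tetrasubstituted vinylpalladium centre may be so slow that stannane homocoupling, protodestannylation and thermal Z/E scrambling of the nonaene outrun the cross-coupling. The fallback sets out from 22 and comes back at 27, changing the coupling to a base-accelerated boron-based one. Stannane 22 would be treated with I2 (1.0 equiv, CH2Cl2, −20 °C, dark) to give with retention the (all-E)-nonaenyl iodide F1. Miyaura borylation (B2pin2, PdCl2(PPh3)2, PPh3, KOPh, toluene, 50 °C) would convert it into the nonaenyl pinacol boronate F2. Suzuki–Miyaura coupling of F2 with triflate 26 (Pd(PPh3)4, TlOEt, THF/H2O, rt), a thallium-base variant that is fast for this hindered triflate class at room temperature, would then give 27.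

Step 2 (allylic oxidation). Peroxyl radicals may attack unselectively, by hydrogen abstraction at the doubly allylic C6' methine, addition to the vinyl group or degradation of the free tertiary carbinol. The fallback sets out from 1 and comes back at 6, moving the oxidation to a stage where the side chain is a simple acetal. Ketone 1 would be converted (ethylene glycol, HC(OMe)3, PPTS, rt) into the (R)-α-ionone ethylene acetal F3 and oxidised (t-BuOOH, Rh2(cap)4, K2CO3, CH2Cl2) to the 3-oxo acetal F4. Reduction with LiBH(s-Bu)3 (THF, −78 °C) would give the (3R,6R)-hydroxy acetal F5, and unmasking (PPTS, wet acetone, rt) would give (3R,6R)-3-hydroxy-α-ionone F6. Excess CH2=CHMgBr (THF, 0 °C) would then give diol 6.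

Step 3 (ketone reduction). Facial selectivity of hydride delivery to C3' may be poor if the ring does not react through the conformer with the pseudoaxial side chain, so that the 3'-epimer forms in quantity. The fallback sets out from 5 and comes back at 8, replacing direct stereocontrol by inversion. Enone 5 would be reduced under Luche conditions (NaBH4, CeCl3·7H2O, MeOH, −78 °C), where the small hydride is expected to enter axially and favour the cis (3'S,6'R) diol F7. Mitsunobu esterification of F7 with palmitic acid (PPh3, DIAD, THF, 0 °C) would invert C3' and install the palmitate in one operation, leaving the tertiary alcohol untouched, to give 8. Any F7 formed in step 3 itself could be recycled the same way.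

Further compounds
F1 | step 13 | (1R,4R)-4-[(1E,3E,5E,7E,9E,11E,13E,15E,17E)-18-iodo-3,7,12,16-tetramethyloctadeca-1,3,5,7,9,11,13,15,17-nonaen-1-yl]-3,5,5-trimethylcyclohex-2-en-1-yl hexadecanoate | I/C=C/C(C)=C/C=C/C(C)=C/C=C/C=C(C)/C=C/C=C(C)/C=C/[C@H]1C(C)=C[C@H](OC(=O)CCCCCCCCCCCCCCC)CC1(C)C
F2 | step 13 | (1R,4R)-3,5,5-trimethyl-4-[(1E,3E,5E,7E,9E,11E,13E,15E,17E)-3,7,12,16-tetramethyl-18-(4,4,5,5-tetramethyl-1,3,2-dioxaborolan-2-yl)octadeca-1,3,5,7,9,11,13,15,17-nonaen-1-yl]cyclohex-2-en-1-yl hexadecanoate | CC1(C)OB(OC1(C)C)/C=C/C(C)=C/C=C/C(C)=C/C=C/C=C(C)/C=C/C=C(C)/C=C/[C@H]1C(C)=C[C@H](OC(=O)CCCCCCCCCCCCCCC)CC1(C)C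
F3 | step 2 | 2-methyl-2-{(E)-2-[(1R)-2,6,6-trimethylcyclohex-2-en-1-yl]ethenyl}-1,3-dioxolane | CC1(OCCO1)/C=C/[C@H]1C(C)=CCCC1(C)C
F4 | step 2 | (4R)-3,5,5-trimethyl-4-[(E)-2-(2-methyl-1,3-dioxolan-2-yl)ethenyl]cyclohex-2-en-1-one | CC1(OCCO1)/C=C/[C@H]1C(C)=CC(=O)CC1(C)C
F5 | step 2 | (1R,4R)-3,5,5-trimethyl-4-[(E)-2-(2-methyl-1,3-dioxolan-2-yl)ethenyl]cyclohex-2-en-1-ol | CC1(OCCO1)/C=C/[C@H]1C(C)=C[C@H](O)CC1(C)C
F6 | step 2 | (3E)-4-[(1R,4R)-4-hydroxy-2,6,6-trimethylcyclohex-2-en-1-yl]but-3-en-2-one | CC(=O)/C=C/[C@H]1C(C)=C[C@H](O)CC1(C)C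
F7 | step 3 | (1S,4R)-4-[(1E)-3-hydroxy-3-methylpenta-1,4-dien-1-yl]-3,5,5-trimethylcyclohex-2-en-1-ol | C=CC(C)(O)/C=C/[C@H]1C(C)=C[C@@H](O)CC1(C)C
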